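## Analysis of the target

Lespeflorin B3 (22) is a 2,3-trans-dihydroflavonol: a chroman-4-one in which benzo ring A (C4a to C8a) is fused to the dihydropyranone ring C (O1, C2, C3, C4), with ring B, a 4-hydroxy-3-prenylphenyl group, on C2. Ring A carries prenyl groups at C6 and C8 and a hydroxyl at C7, with hydrogen only at C5, so it is a pentasubstituted, electron-rich benzene. The two stereocentres are C2 (R, bearing ring B) and C3 (R, bearing the hydroxyl). They are adjacent and trans, so both substituents are equatorial on the half-chair of ring C. The sensitive groups are the three prenyl groups, each ortho to a phenol (acid closes them to 2,2-dimethylchromans, electrophilic oxidants attack the trisubstituted alkenes), and the β-aryloxy α-hydroxy ketone of ring C, which opens under base by retro-oxa-Michael reaction with loss of both stereocentres and is dehydrogenated to the flavonol by oxidants. The difficulty is to set the C2/C3 pair in absolute terms without dihydroxylation or electrophilic epoxidation reagents, which would also consume the prenyl alkenes, and to keep every late step away from strong acid and base. The strategy rests on the place of the C2–C3 unit in ring C: it lies between the O1–C2 bond and the C3–C4 bond, so a two-carbon alkene that already carries ring B on C2 and an oxygen on C3 can be inserted between the phenol oxygen (O1) and the formyl carbon (C4) of a salicylaldehyde holding the complete ring A.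

## Retrosynthetic reasoning

22 from 21. The last operation is only O–Si cleavage. All three hydroxyls (O7 and O4′ as triisopropylsilyl ethers, O3 as a tert-butyldimethylsilyl ether) are released together by buffered fluoride, so the base-labile dihydroflavonol never meets a basic ester cleavage.

21 from 20 and 19. The C4 carbonyl is traced to a C4 alcohol and that to a C4 methyl ether. C4 is benzylic to a ring with an ortho oxygen (O1) and a para oxygen (O7), so the ether ionises easily and is exchanged for hydroxyl by solvolysis. The C4 configuration is irrelevant because oxidation removes it. The oxidant has to be neutral and must not be an electrophilic oxygen donor, because of the prenyl groups.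

19 from 18 and 17. The oxygen on C3 arrives from the ring-forming step as an acetate and is changed to a silyl ether before C4 is ionised. An acetate on C3 can bridge to a C4 cation as an acetoxonium ion, whose hydrolysis can hand the acyl group to O4. Its later removal next to the ketone would also need base. Hydride cleavage of the ester at the stage of 17, where no carbonyl group is present, followed by silylation, avoids both problems at the cost of one step.

17 from 7, 14 and 15. This is the key disconnection: C3–C4 and O1–C2 are cut. These two bonds flank the stereogenic C2–C3 unit, and cutting them divides the molecule into two pieces of similar size. The salicylaldehyde 7 holds all of ring A with O1 and C4, and the (E)-enol acetate 14 holds ring B, C2, C3 and the C3 oxygen at its final oxidation level. Cuts elsewhere in ring C (C4–C4a or the bonds of ring A) would leave C2 and C3 to be made beforehand on a separate scaffold. In the forward direction the orthoformate 15 turns the formyl group of 7 into the acetal 16 and then into an O-methyl oxocarbenium ion. The alkene of 14 has to bond to it through the acetoxy-bearing carbon, and the phenol oxygen has to close the ring on the benzylic carbon, with the absolute configuration imposed by a chiral counter-anion.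

7 from 6, 5, 3, 2 and 1. The two prenyl groups of ring A are cut at their aryl–CH2 bonds and traced to the diiodide 3 and the stannane 4. Iodination of 1 is regiochemically unambiguous, since C3 and C5 are the only positions activated by both hydroxyls, whereas direct base-mediated C-prenylation of a resorcinol aldehyde gives O- and C-alkylated mixtures of mono- and di-substituted products. The phenols are masked as methoxymethyl ethers (3, 5) for the coupling and then released (6). Only O4 is silylated to give 7, because the O2 hydroxyl is held in a hydrogen bond to the formyl group and must stay free as the ring-closing nucleophile.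

14 from 13, 12, 10, 9 and 8. The enol C–O bond is cut and formed with retention from the (E)-alkenylboron compound 13. Enol acetylation of an arylacetaldehyde gives E/Z mixtures, and the geometry bears on the facial selectivity of the key step. Compound 13 comes from the pinacol boronate 12, which is made in one step and with trans selectivity from the aldehyde 10 and the diborylmethane 11. The aldehyde 10 comes from commercial 8 by silylation (9) and coupling with 4.

## Alternatives that were turned down

Alternative 1: Ring A is cut at C4a–C5 and C8–C8a. The forward key step would be a Diels–Alder reaction between the ring C dienophile A2 (an enantiopure 2-aryl-3-silyloxy-2,3-dihydropyran-4-one with a phenylsulfinyl group on the future C4a) and the diene A3 (C5 to C8 with both prenyl groups, the C7 oxygen as a silyl enol ether and a methoxy group on the future C5). Sulfoxide elimination, loss of the methoxy group and loss of the O7 silyl group would aromatise the adduct to the bis-silyl ether A1.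
- For: both stereocentres exist before the uncertain step and are not touched by it. The prenyl pattern of ring A is dictated by the diene, so no arene substitution is needed. A1 is one deprotection from the target.
- Against: the C4a=C8a bond of A2 is a vinylogous ester alkene, trisubstituted and poorly dienophilic even with the sulfinyl group. A3 is a fully substituted, hydrolytically labile diene that must reach the s-cis form against its own substituents and must be made with defined geometry. The heat required invites premature sulfoxide elimination, ene reactions of the prenyl groups and epimerisation at C3 next to the ketone. An enantioselective synthesis of A2 is a multi-step problem of its own.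
- Comparison: Alternative 1 is stronger in that the absolute configuration does not depend on an untested catalytic step and the endgame is shorter. The chosen strategy offers instead short access to both partners from simple benzaldehydes and creation of both stereocentres in the convergent step.

Alternative 2: Rings A and C are cut together at C4a–C8a, C5–C6 and C7–C8. The forward key step would be a [2+2+2] cyclotrimerisation, under a cationic monovalent rhodium bisphosphine catalyst, of the tethered diyne A5 (chain O1–C2–C3–C4 with an alkynyl ether on O1 and an ethynyl ketone at C4) with the prenyl siloxyalkyne A6, giving the tris-silyl ether A4.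
- For: this is the most convergent plan. The benzene ring is created fully substituted, and the tether enforces the closure of ring C.
- Against: the orientation of A6 in the intermolecular insertion is not fixed by the tether, so the isomer with prenyl at C7 and silyloxy at C6 can form. Ynol ethers and siloxyalkynes are fragile towards acid, heat and moisture. A5 is a β-alkynyloxy ketone with an acidic C3–H and can eliminate. Making a secondary benzylic ynol ether with defined C2 configuration is difficult. The prenyl alkenes can enter enyne pathways at the metal.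
- Comparison: Alternative 2 is stronger in convergence and in forming two rings at once. The chosen strategy fixes the ring A pattern in the starting arene and asks the uncertain step to close only one ring.

Alternative 3: Only C4–C4a is cut. The forward key step would be halogen–lithium exchange at the future C4a of the aryl bromide A8, followed by intramolecular acylation by its N-methoxy-N-methylamide (a Parham-type cyclisation), closing ring C to the tris-silyl ether A7.
- For: the ring closure is a known reaction type with a chelated tetrahedral intermediate that prevents over-addition. Both stereocentres are set beforehand. A7 is one step from the target.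
- Against: A8 needs the O1–C2 aryl ether to be formed at a secondary, para-silyloxybenzylic carbon with a hindered 2,6-disubstituted bromophenol. That centre ionises easily, so clean inversion is doubtful. In A8 the aryloxy group is β to the amide carbonyl and C3–H is α, so elimination of aryloxide competes under the strongly basic exchange conditions. The benzylic-allylic CH2 of the neighbouring prenyl group can quench the aryllithium. The 2,3-dioxygenated acid precursor would normally come from alkene oxidation, which conflicts with prenyl groups and forces their late introduction, lengthening the sequence.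
- Comparison: Alternative 3 is stronger on precedent for the ring closure and on early control of configuration. The chosen strategy is shorter and convergent and forms both ring bonds and both stereocentres in one step.

Key step: step 11

Assumption: the sense of induction of the confined chiral acid in step 11 cannot be derived from the known reactions, so the route is written for the catalyst antipode that gives (2R,3S)-17, to be identified in a first pair of small runs with both antipodes.

Abbreviations in names: prenyl = 3-methylbut-2-en-1-yl; TIPS = triisopropylsilyl; TBS = tert-butyldimethylsilyl; MOM = methoxymethyl; Bpin = 4,4,5,5-tetramethyl-1,3,2-dioxaborolan-2-yl.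

## Steps

Step 1
Reactants: 1 2,4-dihydroxybenzaldehyde
Product: 2 2,4-dihydroxy-3,5-diiodobenzaldehyde
Conditions: ICl (2.2 equiv), AcOH, rt
Reagents that add atoms: iodine monochloride, ClI
Why: Electrophilic aromatic iodination; C3 and C5 are the only positions ortho or para to both hydroxyls, while C6 is meta to both and deactivated by the formyl group, so twofold iodination can give only this isomer.

Step 2
Reactants: 2 2,4-dihydroxy-3,5-diiodobenzaldehyde
Product: 3 3,5-diiodo-2,4-bis(methoxymethoxy)benzaldehyde
Conditions: NaH (2.4 equiv), MOMCl (2.6 equiv), DMF, 0 °C → rt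
Reagents that add atoms: chloromethyl methyl ether, COCCl
Why: Williamson O-alkylation of the two acidic iodophenoxides by a small, reactive electrophile; the acetal ethers remove the phenolic protons before the organometallic step and withstand it.

Step 3
Reactants: 3 3,5-diiodo-2,4-bis(methoxymethoxy)benzaldehyde; 4 tributyl(prenyl)stannane
Product: 5 2,4-bis(methoxymethoxy)-3,5-diprenylbenzaldehyde
Conditions: 4 (2.6 equiv), Pd(PPh3)4 (10 mol %), DMF, 95 °C
Reagents that add atoms: 4 tributyl(prenyl)stannane, CCCC[Sn](CCCC)(CCCC)CC=C(C)C
Why: Twofold Stille coupling of aryl iodides with an allylic stannane; reductive elimination at the less hindered allyl terminus should give the linear prenyl arene, and aldehyde and acetal ethers are inert to the neutral conditions.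

Step 4
Reactants: 5 2,4-bis(methoxymethoxy)-3,5-diprenylbenzaldehyde
Product: 6 2,4-dihydroxy-3,5-diprenylbenzaldehyde
Conditions: 3 M HCl (aq), MeOH, 45 °C; aqueous work-up
Reagents that add atoms: none
Why: Acid-catalysed acetal cleavage with transfer of the CH2 unit to methanol; dilute acid at moderate temperature is the standard release of methoxymethyl-protected ortho-prenyl phenols and is too mild for chroman closure, and any aldehyde dimethyl acetal reverts on aqueous work-up.

Step 5
Reactants: 6 2,4-dihydroxy-3,5-diprenylbenzaldehyde
Product: 7 2-hydroxy-3,5-diprenyl-4-(TIPS-oxy)benzaldehyde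
Conditions: TIPSOTf (1.05 equiv), 2,6-lutidine, CH2Cl2, −78 → 0 °C
Reagents that add atoms: triisopropylsilyl trifluoromethanesulfonate, CC(C)[Si](OS(=O)(=O)C(F)(F)F)(C(C)C)C(C)C
Why: Site-selective O-silylation; the O2 hydroxyl is tied in an intramolecular hydrogen bond to the formyl oxygen and is the poorer nucleophile, while the O4 hydroxyl is free and more acidic, and the reactive silyl triflate overcomes the two flanking prenyl groups.

Step 6
Reactants: 8 4-hydroxy-3-iodobenzaldehyde
Product: 9 3-iodo-4-(TIPS-oxy)benzaldehyde
Conditions: TIPSCl (1.2 equiv), imidazole, DMF, rt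
Reagents that add atoms: triisopropylsilyl chloride, CC(C)[Si](Cl)(C(C)C)C(C)C
Why: Standard silylation of an acidic phenol; the bulky silyl ether is chosen to survive the later base, fluoride-free coupling and acid steps.

Step 7
Reactants: 9 3-iodo-4-(TIPS-oxy)benzaldehyde; 4 tributyl(prenyl)stannane
Product: 10 3-prenyl-4-(TIPS-oxy)benzaldehyde
Conditions: 4 (1.3 equiv), Pd(PPh3)4 (5 mol %), toluene, 100 °C
Reagents that add atoms: 4 tributyl(prenyl)stannane, CCCC[Sn](CCCC)(CCCC)CC=C(C)C
Why: Stille coupling as in step 3 at an iodide with one ortho substituent; a non-nucleophilic solvent is used so that the aryl silyl ether para to the formyl group is not cleaved.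

Step 8
Reactants: 10 3-prenyl-4-(TIPS-oxy)benzaldehyde; 11 bis(Bpin)methane
Product: 12 (E)-2-{2-[3-prenyl-4-(TIPS-oxy)phenyl]ethenyl}-4,4,5,5-tetramethyl-1,3,2-dioxaborolane
Conditions: 11 (1.2 equiv), LiTMP (lithium 2,2,6,6-tetramethylpiperidide, 1.2 equiv), THF, 0 °C; then 10, −78 °C → rt
Reagents that add atoms: 11 bis(Bpin)methane, CC1(C)OB(CB2OC(C)(C)C(C)(C)O2)OC1(C)C
Why: Boron–Wittig olefination; the α-diboryl carbanion adds to the aldehyde and elimination of a boron–oxygen pair gives the one-carbon-homologated alkenyl boronate, for which the trans isomer is strongly favoured with aryl aldehydes.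

Step 9
Reactants: 12 (E)-alkenyl pinacol boronate
Product: 13 potassium (E)-trifluoro{2-[3-prenyl-4-(TIPS-oxy)phenyl]ethenyl}borate
Conditions: KHF2 (4.5 M aq, 4 equiv), MeOH, 0 °C, short contact; extraction into acetone
Reagents that add atoms: potassium hydrogen difluoride, F.[F-].[K+]
Why: Ligand exchange at boron from pinacol to fluoride gives the tetracoordinate salt that couples best in the next step; contact is kept short and cold because bifluoride can also cleave aryl silyl ethers, of which the ortho-substituted TIPS ether is the most resistant.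

Step 10
Reactants: 13 potassium (E)-alkenyltrifluoroborate
Product: 14 (E)-2-[3-prenyl-4-(TIPS-oxy)phenyl]ethenyl acetate
Conditions: AcOH (3 equiv), CuBr (10 mol %), DMAP (20 mol %), 4 Å MS, O2 (1 atm), MeCN, 40 °C
Reagents that add atoms: acetic acid, CC(=O)O
Why: Chan–Lam-type oxidative C–O coupling of an alkenyltrifluoroborate with a carboxylic acid; transmetalation to copper and C–O reductive elimination occur with retention, so the (E) geometry of 13 is carried into the enol ester.

Step 11
Reactants: 7 2-hydroxy-3,5-diprenyl-4-(TIPS-oxy)benzaldehyde; 14 (E)-2-[3-prenyl-4-(TIPS-oxy)phenyl]ethenyl acetate; 15 trimethyl orthoformate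
Product: 17 (2R,3S,4R)-4-methoxy-6,8-diprenyl-2-[3-prenyl-4-(TIPS-oxy)phenyl]-7-(TIPS-oxy)chroman-3-yl acetate (2,3-trans-3,4-trans), via salicylaldehyde dimethyl acetal 16 (not isolated)
Conditions: 15 (2 equiv), confined chiral imidodiphosphorimidate Brønsted acid (IDPi, 5 mol %), CH2Cl2, −20 °C; then 14 (1.3 equiv), 5 Å MS, −60 → −40 °C
Reagents that add atoms: 15 trimethyl orthoformate, COC(OC)OC
Why: Proposed new method: the chiral acid first catalyses acetal formation from 7 and 15 to give 16 and then ionises 16 to an O-methyl oxocarbenium ion (the protonated form of an ortho-quinone methide methyl ether) that stays paired with the confined chiral anion and hydrogen-bonded to it through the phenol. The enol acetate 14 attacks this ion through its acetoxy-bearing carbon, forming C3–C4, because this places the charge on the benzylic carbon where the para-silyloxyphenyl group and the neighbouring acetate (as a five-membered acetoxonium ion) stabilise it, an acyloxy group alone being the weaker donor. The phenol oxygen then forms O1–C2 and closes six-membered ring C, 6-endo with respect to the former C2=C3 bond (6-exo-tet if counted on the bridged ion), so the overall change equals an inverse-demand hetero-[4+2] cycloaddition. The closest known reaction types are the achiral acid-catalysed union of salicylaldehydes, orthoformates and styrenes to 2,4-cis-4-alkoxy-2-arylchromans and chiral Brønsted acid catalysed [4+2] cycloadditions of ortho-quinone methides; an enol ester as the two-carbon partner and counter-anion control of its facial selectivity are the untested elements. C3 is set in the C–C bond formation and its absolute sense by the chiral anion; C2 is set relative to C3, since the (E)-alkene and the trans-disposed acetoxonium ion, opened with inversion by the phenol, place aryl and acetoxy trans and equatorial; C4 follows from the approach inside the ion pair, is expected 2,4-cis (4R), and is of no consequence because it later becomes the carbonyl carbon. The step needs regioselectivity (aryl against acetoxy as cation stabiliser, secured by the para oxygen of ring B), chemoselectivity over the three prenyl alkenes (the donor-conjugated enol acetate is the better π-nucleophile and neither prenyl group of 7 can reach the cationic carbon intramolecularly) and survival of the prenyl group next to the free phenol (catalytic acid, low temperature, sieves to take up methanol).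

Step 12
Reactants: 17 (2R,3S,4R)-4-methoxy-chroman-3-yl acetate
Product: 18 (2R,3S,4R)-4-methoxy-6,8-diprenyl-2-[3-prenyl-4-(TIPS-oxy)phenyl]-7-(TIPS-oxy)chroman-3-ol
Conditions: DIBAL-H (i-Bu2AlH, 2.5 equiv), CH2Cl2, −78 °C; aq. potassium sodium tartrate work-up
Reagents that add atoms: none
Why: Reductive cleavage of the ester by hydride; this is non-basic, spares the aryl silyl ethers, the benzylic methyl ether and the alkenes at low temperature, and leaves all three stereocentres untouched.

Step 13
Reactants: 18 (2R,3S,4R)-4-methoxy-chroman-3-ol
Product: 19 (2R,3S,4R)-3-(TBS-oxy)-4-methoxy-6,8-diprenyl-2-[3-prenyl-4-(TIPS-oxy)phenyl]-7-(TIPS-oxy)chroman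
Conditions: TBSCl (2 equiv), imidazole, DMAP (cat.), DMF, 40 °C
Reagents that add atoms: tert-butyldimethylsilyl chloride, CC(C)(C)[Si](C)(C)Cl
Why: Silylation of the equatorial secondary alcohol under conditions free of Lewis acid, so that the ionisable C4 ether is not activated; a silyl ether cannot bridge to C4 in the next step and is removed together with the aryl silyl ethers at the end.

Step 14
Reactants: 19 (2R,3S,4R)-3-(TBS-oxy)-4-methoxychroman
Product: 20 (2R,3S)-3-(TBS-oxy)-6,8-diprenyl-2-[3-prenyl-4-(TIPS-oxy)phenyl]-7-(TIPS-oxy)chroman-4-ol (mixture of C4 epimers)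
Conditions: PPTS (0.3 equiv), THF–H2O (4:1), 40 °C
Reagents that add atoms: water, O
Why: SN1 solvolysis of a benzylic methyl ether; the C4 cation is stabilised by the ortho oxygen O1 and the para silyloxy group, so mild acid is enough and water is the only nucleophile present in quantity, while the secondary silyl ether, the aryl silyl ethers and the prenyl alkenes should tolerate pyridinium acid.

Step 15
Reactants: 20 (2R,3S)-3-(TBS-oxy)chroman-4-ol (C4 epimers)
Product: 21 (2R,3R)-3-(TBS-oxy)-6,8-diprenyl-2-[3-prenyl-4-(TIPS-oxy)phenyl]-7-(TIPS-oxy)chroman-4-one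
Conditions: Dess–Martin periodinane (1.5 equiv), pyridine, CH2Cl2, 0 °C → rt
Reagents that add atoms: none
Why: Dess–Martin oxidation of a secondary benzylic alcohol; both C4 epimers converge on one ketone, the periodinane does not epoxidise alkenes, and the buffered neutral medium gives no enolisation, so C3 keeps its configuration (its descriptor changes from S to R only because C4 now outranks C2).

Step 16
Reactants: 21 (2R,3R)-3-(TBS-oxy)chroman-4-one
Product: 22 lespeflorin B3, (2R,3R)-3,7-dihydroxy-2-(4-hydroxy-3-prenylphenyl)-6,8-diprenylchroman-4-one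
Conditions: TBAF (5 equiv), AcOH (5 equiv), THF, 0 °C → rt
Reagents that add atoms: none
Why: Fluoride-mediated cleavage of the two aryl silyl ethers and the α-keto secondary silyl ether in one operation; the acetic acid buffer keeps the phenols protonated so that the retro-oxa-Michael opening of ring C and enolisation at C3 do not set in, and C2 and C3 are not touched.

## Compound list

1 | 2,4-dihydroxybenzaldehyde | O=Cc1ccc(O)cc1O | starting material
2 | 2,4-dihydroxy-3,5-diiodobenzaldehyde | O=Cc1cc(I)c(O)c(I)c1O | intermediate
3 | 3,5-diiodo-2,4-bis(methoxymethoxy)benzaldehyde | COCOc1c(I)cc(C=O)c(OCOC)c1I | intermediate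
4 | tributyl(3-methylbut-2-en-1-yl)stannane | CCCC[Sn](CCCC)(CCCC)CC=C(C)C | starting material
5 | 2,4-bis(methoxymethoxy)-3,5-bis(3-methylbut-2-en-1-yl)benzaldehyde | COCOc1c(CC=C(C)C)cc(C=O)c(OCOC)c1CC=C(C)C | intermediate
6 | 2,4-dihydroxy-3,5-bis(3-methylbut-2-en-1-yl)benzaldehyde | CC(C)=CCc1cc(C=O)c(O)c(CC=C(C)C)c1O | intermediate
7 | 2-hydroxy-3,5-bis(3-methylbut-2-en-1-yl)-4-[(triisopropylsilyl)oxy]benzaldehyde | CC(C)=CCc1cc(C=O)c(O)c(CC=C(C)C)c1O[Si](C(C)C)(C(C)C)C(C)C | intermediate
8 | 4-hydroxy-3-iodobenzaldehyde | O=Cc1ccc(O)c(I)c1 | starting material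
9 | 3-iodo-4-[(triisopropylsilyl)oxy]benzaldehyde | O=Cc1ccc(O[Si](C(C)C)(C(C)C)C(C)C)c(I)c1 | intermediate
10 | 3-(3-methylbut-2-en-1-yl)-4-[(triisopropylsilyl)oxy]benzaldehyde | CC(C)=CCc1cc(C=O)ccc1O[Si](C(C)C)(C(C)C)C(C)C | intermediate
11 | bis(4,4,5,5-tetramethyl-1,3,2-dioxaborolan-2-yl)methane | CC1(C)OB(CB2OC(C)(C)C(C)(C)O2)OC1(C)C | starting material
12 | (E)-4,4,5,5-tetramethyl-2-{2-[3-(3-methylbut-2-en-1-yl)-4-[(triisopropylsilyl)oxy]phenyl]ethenyl}-1,3,2-dioxaborolane | CC(C)=CCc1cc(/C=C/B2OC(C)(C)C(C)(C)O2)ccc1O[Si](C(C)C)(C(C)C)C(C)C | intermediate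
13 | potassium (E)-trifluoro{2-[3-(3-methylbut-2-en-1-yl)-4-[(triisopropylsilyl)oxy]phenyl]ethenyl}borate | CC(C)=CCc1cc(/C=C/[B-](F)(F)F)ccc1O[Si](C(C)C)(C(C)C)C(C)C.[K+] | intermediate
14 | (E)-2-[3-(3-methylbut-2-en-1-yl)-4-[(triisopropylsilyl)oxy]phenyl]ethenyl acetate | CC(=O)O/C=C/c1ccc(O[Si](C(C)C)(C(C)C)C(C)C)c(CC=C(C)C)c1 | intermediate
15 | trimethyl orthoformate | COC(OC)OC | starting material
16 | 6-(dimethoxymethyl)-2,4-bis(3-methylbut-2-en-1-yl)-3-[(triisopropylsilyl)oxy]phenol | COC(OC)c1cc(CC=C(C)C)c(O[Si](C(C)C)(C(C)C)C(C)C)c(CC=C(C)C)c1O | intermediate (not isolated)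
17 | (2R,3S,4R)-4-methoxy-6,8-bis(3-methylbut-2-en-1-yl)-2-{3-(3-methylbut-2-en-1-yl)-4-[(triisopropylsilyl)oxy]phenyl}-7-[(triisopropylsilyl)oxy]chroman-3-yl acetate | CC(C)=CCc1cc([C@H]2Oc3c(cc(CC=C(C)C)c(O[Si](C(C)C)(C(C)C)C(C)C)c3CC=C(C)C)[C@@H](OC)[C@@H]2OC(C)=O)ccc1O[Si](C(C)C)(C(C)C)C(C)C | intermediate
18 | (2R,3S,4R)-4-methoxy-6,8-bis(3-methylbut-2-en-1-yl)-2-{3-(3-methylbut-2-en-1-yl)-4-[(triisopropylsilyl)oxy]phenyl}-7-[(triisopropylsilyl)oxy]chroman-3-ol | CC(C)=CCc1cc([C@H]2Oc3c(cc(CC=C(C)C)c(O[Si](C(C)C)(C(C)C)C(C)C)c3CC=C(C)C)[C@@H](OC)[C@@H]2O)ccc1O[Si](C(C)C)(C(C)C)C(C)C | intermediate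
19 | (2R,3S,4R)-3-[(tert-butyldimethylsilyl)oxy]-4-methoxy-6,8-bis(3-methylbut-2-en-1-yl)-2-{3-(3-methylbut-2-en-1-yl)-4-[(triisopropylsilyl)oxy]phenyl}-7-[(triisopropylsilyl)oxy]chroman | CC(C)=CCc1cc([C@H]2Oc3c(cc(CC=C(C)C)c(O[Si](C(C)C)(C(C)C)C(C)C)c3CC=C(C)C)[C@@H](OC)[C@@H]2O[Si](C)(C)C(C)(C)C)ccc1O[Si](C(C)C)(C(C)C)C(C)C | intermediate
20 | (2R,3S)-3-[(tert-butyldimethylsilyl)oxy]-6,8-bis(3-methylbut-2-en-1-yl)-2-{3-(3-methylbut-2-en-1-yl)-4-[(triisopropylsilyl)oxy]phenyl}-7-[(triisopropylsilyl)oxy]chroman-4-ol, both C4 epimers | CC(C)=CCc1cc([C@H]2Oc3c(cc(CC=C(C)C)c(O[Si](C(C)C)(C(C)C)C(C)C)c3CC=C(C)C)C(O)[C@@H]2O[Si](C)(C)C(C)(C)C)ccc1O[Si](C(C)C)(C(C)C)C(C)C | intermediate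
21 | (2R,3R)-3-[(tert-butyldimethylsilyl)oxy]-6,8-bis(3-methylbut-2-en-1-yl)-2-{3-(3-methylbut-2-en-1-yl)-4-[(triisopropylsilyl)oxy]phenyl}-7-[(triisopropylsilyl)oxy]chroman-4-one | CC(C)=CCc1cc([C@H]2Oc3c(cc(CC=C(C)C)c(O[Si](C(C)C)(C(C)C)C(C)C)c3CC=C(C)C)C(=O)[C@@H]2O[Si](C)(C)C(C)(C)C)ccc1O[Si](C(C)C)(C(C)C)C(C)C | intermediate
22 | lespeflorin B3, (2R,3R)-3,7-dihydroxy-2-[4-hydroxy-3-(3-methylbut-2-en-1-yl)phenyl]-6,8-bis(3-methylbut-2-en-1-yl)chroman-4-one | CC(C)=CCc1cc([C@H]2Oc3c(cc(CC=C(C)C)c(O)c3CC=C(C)C)C(=O)[C@@H]2O)ccc1O | target

## Step count and least certain steps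

Total: 16 steps. Longest linear sequence: 11 steps (steps 1 to 5 and 11 to 16 from 1; the ring B branch from 8, steps 6 to 10 and 11 to 16, is equally long).

**Step 11 (key step, proposed new method).**
- What may go wrong: C–C bond formation may not compete. The acetoxy group lowers the nucleophilicity of the alkene while the oxocarbenium ion is strongly stabilised by the para silyloxy group. Methanol addition across the enol acetate, Prins or ene capture of the ion by a prenyl alkene, or acid-induced closure of the prenyl group onto the neighbouring free phenol can then take over. A second failure mode is poor facial discrimination in a loose ion pair, which would give the trans acetate in low enantiomeric purity.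
- Fallback (known chemistry; sets out from 5 and 8, comes back at 22): addition of MeMgBr to 5 (THF, 0 °C) gives 1-[2,4-bis(methoxymethoxy)-3,5-diprenylphenyl]ethan-1-ol F1, which Dess–Martin periodinane oxidises to 1-[2,4-bis(methoxymethoxy)-3,5-diprenylphenyl]ethan-1-one F2. Compound 8 is protected (MOMCl, i-Pr2NEt) as 3-iodo-4-(methoxymethoxy)benzaldehyde F3 and coupled with 4 as in step 7 to give 4-(methoxymethoxy)-3-prenylbenzaldehyde F4. Claisen–Schmidt condensation of F2 with F4 (KOH, EtOH, rt) gives (E)-1-[2,4-bis(methoxymethoxy)-3,5-diprenylphenyl]-3-[4-(methoxymethoxy)-3-prenylphenyl]prop-2-en-1-one F5. Juliá–Colonna epoxidation (poly-leucine, urea–H2O2, DBU, THF) is a nucleophilic epoxidation that leaves the prenyl alkenes alone and gives the trans-epoxy ketone [2,4-bis(methoxymethoxy)-3,5-diprenylphenyl]{(2R,3S)-3-[4-(methoxymethoxy)-3-prenylphenyl]oxiran-2-yl}methanone F6, the polymer antipode being chosen for this sense. HCl in MeOH at 45 °C then removes the three MOM groups, and the freed 2′-phenol opens the epoxide at its benzylic carbon with inversion while the carbinol carbon is retained as C3, so that 22 is reached directly.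

**Step 3.**
- What may go wrong: incomplete coupling at C3, which is flanked by two alkoxy groups; protodeiodination; or allylic transposition at palladium giving the 1,1-dimethylallyl isomer.
- Fallback (sets out from 1, comes back at 6): O-allylation of 1 at the more acidic 4-hydroxyl (allyl bromide, K2CO3, acetone) gives 4-(allyloxy)-2-hydroxybenzaldehyde F7. Claisen rearrangement (N,N-diethylaniline, 190 °C) gives 3-allyl-2,4-dihydroxybenzaldehyde F8; any 5-allyl isomer converges in the next round. A second allylation gives 3-allyl-4-(allyloxy)-2-hydroxybenzaldehyde F9, and a second Claisen rearrangement into the one remaining ortho position gives 3,5-diallyl-2,4-dihydroxybenzaldehyde F10. Twofold cross-metathesis with 2-methylbut-2-ene (second-generation Grubbs catalyst, RuCl2(=CHPh)(PCy3)(H2IMes), CH2Cl2, 40 °C) converts both allyl groups into prenyl groups and gives 6, bypassing steps 1 to 4.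

**Step 10 (with step 9 before it).**
- What may go wrong: protodeboronation or oxidative homocoupling at copper instead of C–O coupling, and in step 9 partial cleavage of the aryl silyl ether by bifluoride.
- Fallback (sets out from 10, comes back at 14): Wittig reaction of 10 with the ylide from (methoxymethyl)triphenylphosphonium chloride and KHMDS gives 1-(2-methoxyethenyl)-3-prenyl-4-(TIPS-oxy)benzene F11 as an E/Z mixture. Hydrolysis (2 M HCl, THF, rt) gives 2-[3-prenyl-4-(TIPS-oxy)phenyl]acetaldehyde F12. Enol acetylation under equilibrating conditions (Ac2O, KOAc, 120 °C) gives 14 together with its geometric isomer (Z)-2-[3-prenyl-4-(TIPS-oxy)phenyl]ethenyl acetate F13, which is separated on AgNO3-impregnated silica and re-equilibrated with catalytic iodine. This is less selective than the boron route but bypasses steps 8 to 10.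

**Step 14.**
- What may go wrong: proton loss from the C4 cation towards the 2H-chromene (a silyl enol ether) instead of capture by water, partial loss of the O3 silyl group, or, if stronger acid is needed, hydration or cyclisation at a prenyl group.
- Fallback (sets out from 19, comes back at 21): DDQ in CH2Cl2 with pH 7 buffer at 0 °C abstracts hydride from C4, the position most activated by the ortho and para oxygens and the methoxy group. Water adds to the resulting O-methyl oxocarbenium ion and the hemiketal collapses to the ketone 21, so that steps 14 and 15 merge and no new compound is made.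

## Further compounds

F1 | step 11 | 1-[2,4-bis(methoxymethoxy)-3,5-bis(3-methylbut-2-en-1-yl)phenyl]ethan-1-ol (racemic) | COCOc1c(CC=C(C)C)cc(C(C)O)c(OCOC)c1CC=C(C)C
F2 | step 11 | 1-[2,4-bis(methoxymethoxy)-3,5-bis(3-methylbut-2-en-1-yl)phenyl]ethan-1-one | COCOc1c(CC=C(C)C)cc(C(C)=O)c(OCOC)c1CC=C(C)C
F3 | step 11 | 3-iodo-4-(methoxymethoxy)benzaldehyde | COCOc1ccc(C=O)cc1I
F4 | step 11 | 4-(methoxymethoxy)-3-(3-methylbut-2-en-1-yl)benzaldehyde | COCOc1ccc(C=O)cc1CC=C(C)C
F5 | step 11 | (E)-1-[2,4-bis(methoxymethoxy)-3,5-bis(3-methylbut-2-en-1-yl)phenyl]-3-[4-(methoxymethoxy)-3-(3-methylbut-2-en-1-yl)phenyl]prop-2-en-1-one | COCOc1ccc(/C=C/C(=O)c2cc(CC=C(C)C)c(OCOC)c(CC=C(C)C)c2OCOC)cc1CC=C(C)C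
F6 | step 11 | [2,4-bis(methoxymethoxy)-3,5-bis(3-methylbut-2-en-1-yl)phenyl]{(2R,3S)-3-[4-(methoxymethoxy)-3-(3-methylbut-2-en-1-yl)phenyl]oxiran-2-yl}methanone | O=C(c1cc(CC=C(C)C)c(OCOC)c(CC=C(C)C)c1OCOC)[C@@H]2O[C@H]2c3ccc(OCOC)c(CC=C(C)C)c3
F7 | step 3 | 4-(allyloxy)-2-hydroxybenzaldehyde | C=CCOc1ccc(C=O)c(O)c1
F8 | step 3 | 3-allyl-2,4-dihydroxybenzaldehyde | C=CCc1c(O)ccc(C=O)c1O
F9 | step 3 | 3-allyl-4-(allyloxy)-2-hydroxybenzaldehyde | C=CCOc1ccc(C=O)c(O)c1CC=C
F10 | step 3 | 3,5-diallyl-2,4-dihydroxybenzaldehyde | C=CCc1cc(C=O)c(O)c(CC=C)c1O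
F11 | step 10 | 1-(2-methoxyethenyl)-3-(3-methylbut-2-en-1-yl)-4-[(triisopropylsilyl)oxy]benzene (E/Z mixture) | COC=Cc1ccc(O[Si](C(C)C)(C(C)C)C(C)C)c(CC=C(C)C)c1
F12 | step 10 | 2-[3-(3-methylbut-2-en-1-yl)-4-[(triisopropylsilyl)oxy]phenyl]acetaldehyde | O=CCc1ccc(O[Si](C(C)C)(C(C)C)C(C)C)c(CC=C(C)C)c1
F13 | step 10 | (Z)-2-[3-(3-methylbut-2-en-1-yl)-4-[(triisopropylsilyl)oxy]phenyl]ethenyl acetate | CC(=O)O/C=C\c1ccc(O[Si](C(C)C)(C(C)C)C(C)C)c(CC=C(C)C)c1
F0 | step 14 | none | none
A1 | alternative 1 | 3,4′-bis-O-(tert-butyldimethylsilyl) lespeflorin B3 | CC(C)=CCc1cc([C@H]2Oc3c(cc(CC=C(C)C)c(O)c3CC=C(C)C)C(=O)[C@@H]2O[Si](C)(C)C(C)(C)C)ccc1O[Si](C)(C)C(C)(C)C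
A2 | alternative 1 | (2R,3R)-3-[(tert-butyldimethylsilyl)oxy]-2-{4-[(tert-butyldimethylsilyl)oxy]-3-(3-methylbut-2-en-1-yl)phenyl}-5-(phenylsulfinyl)-2,3-dihydro-4H-pyran-4-one | CC(C)=CCc1cc([C@H]2OC=C(S(=O)c3ccccc3)C(=O)[C@@H]2O[Si](C)(C)C(C)(C)C)ccc1O[Si](C)(C)C(C)(C)C
A3 | alternative 1 | {[1-methoxy-7-methyl-2-(3-methylbut-2-en-1-yl)octa-1,3,6-trien-3-yl]oxy}trimethylsilane | COC=C(CC=C(C)C)C(O[Si](C)(C)C)=CCC=C(C)C
A4 | alternative 2 | 3,4′-bis-O-(tert-butyldimethylsilyl)-7-O-(triisopropylsilyl) lespeflorin B3 | CC(C)=CCc1cc([C@H]2Oc3c(cc(CC=C(C)C)c(O[Si](C(C)C)(C(C)C)C(C)C)c3CC=C(C)C)C(=O)[C@@H]2O[Si](C)(C)C(C)(C)C)ccc1O[Si](C)(C)C(C)(C)C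
A5 | alternative 2 | (4R,5R)-4-[(tert-butyldimethylsilyl)oxy]-5-{4-[(tert-butyldimethylsilyl)oxy]-3-(3-methylbut-2-en-1-yl)phenyl}-5-[(5-methylhex-4-en-1-yn-1-yl)oxy]pent-1-yn-3-one | CC(C)=CCc1cc([C@@H](OC#CCC=C(C)C)[C@@H](O[Si](C)(C)C(C)(C)C)C(=O)C#C)ccc1O[Si](C)(C)C(C)(C)C
A6 | alternative 2 | triisopropyl[(5-methylhex-4-en-1-yn-1-yl)oxy]silane | CC(C)=CCC#CO[Si](C(C)C)(C(C)C)C(C)C
A7 | alternative 3 | lespeflorin B3 tris(tert-butyldimethylsilyl) ether | CC(C)=CCc1cc([C@H]2Oc3c(cc(CC=C(C)C)c(O[Si](C)(C)C(C)(C)C)c3CC=C(C)C)C(=O)[C@@H]2O[Si](C)(C)C(C)(C)C)ccc1O[Si](C)(C)C(C)(C)C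
A8 | alternative 3 | (2R,3R)-3-{2-bromo-5-[(tert-butyldimethylsilyl)oxy]-4,6-bis(3-methylbut-2-en-1-yl)phenoxy}-2-[(tert-butyldimethylsilyl)oxy]-3-{4-[(tert-butyldimethylsilyl)oxy]-3-(3-methylbut-2-en-1-yl)phenyl}-N-methoxy-N-methylpropanamide | CC(C)=CCc1cc([C@@H](Oc2c(Br)cc(CC=C(C)C)c(O[Si](C)(C)C(C)(C)C)c2CC=C(C)C)[C@@H](O[Si](C)(C)C(C)(C)C)C(=O)N(C)OC)ccc1O[Si](C)(C)C(C)(C)C
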